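## Structural features

The target is an ent-labdane: a trans-fused decalin (ring A = C1–C5/C10, ring B = C5–C10) with a gem-dimethyl group at C4, an angular methyl at C10, a C8 methyl on a trisubstituted C7=C8 alkene, and a six-carbon side chain on C9. Three contiguous stereocentres span the ring fusion (C5, C10, C9; 5S, 9R, 10S). H-5 and H-9 lie on the face opposite the C10 methyl, so C11 is equatorial and cis to that methyl. Ring A carries a cis-2,3-diol (2S, 3R) on the face opposite the C10 methyl: the C2 oxygen is equatorial and acetylated, the C3 hydroxyl is axial, neopentyl and free. The side chain ends in an E-trisubstituted allylic acetate (C13=C14, C15–OAc). Fragile points are the allylic acetate (ionisation, SN2′, hydrolysis), acetyl migration between O2 and O3, acid-induced drift of the C7=C8 alkene towards C8=C9, and the presence of three alkenes, which rules out a late dihydroxylation. The real difficulty lies in three places: the C4 quaternary carbon wedged between the C5 fusion centre and the oxygenated C3; the C9 centre that must be set next to quaternary C10 without losing the C7=C8 position; and the absolute configuration, which is opposite to that of the common labdane chiral pool. The key step exploits the fact that ring B, with its C5 stereocentre, its C7=C8(C17)–C9 unit and the C4 carbon bearing two methyls, is atom for atom the skeleton of 1 once a hydrogen is added to the isopropenyl CH2. Only the C3–C4 bond is then missing from ring A, and because C3 is oxygenated in the target, the ring-closing carbon can arrive as a nitrile carbon and leave a ketone exactly where the 2,3-diol must be built.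

## Logic of the disconnections

29 ⇒ 28. The two acyl–oxygen bonds at O15 and O2 are cut. The three hydroxyls of 28 differ enough (primary, equatorial secondary, axial neopentyl secondary) that no protecting group is needed. The forward acetylation must stop before the axial O3 reacts.

28 ⇒ 27 ⇒ 26. The diol is masked as an acetonide and C15 is raised to the ester level; no skeletal bond is cut. This lets the side chain arrive as a stereodefined enoate and lets the diol survive organometallic, oxidative and Mitsunobu steps. The forward steps need a hydride reduction and a mild acid hydrolysis that leave the C7=C8 alkene and the allylic alcohol alone.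

26 ⇒ 23 (through 25 and 24). The C9–H bond is cut and a C7–O bond restored with the alkene at C8=C9. This trades the hard C9 centre (next to quaternary C10) for an easy C7 carbinol. The forward reductive transposition must deliver hydrogen to the upper face of C9, which demands that the C7 oxygen of 23 be down.

23 ⇒ 22 ⇒ 21. The C7 oxygen is traced back to a C9 oxygen by a 1,3-transposition. C9 thereby becomes a carbinol carbon that derives from a ketone. The forward steps need an oxidative allylic shift towards C7 and a hydride attack on C7 from the face opposite the C10 methyl.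

21 ⇒ 17 + 19 (through 20). The C12–C13 bond is cut. The complete E-trisubstituted alkene then comes from a four-carbon enol triflate of fixed geometry. The forward step needs hydroboration of the vinyl group only and cross-coupling with retention.

19 ⇒ 18. The enol C–O(sulfonyl) bond is cut. The forward step must give the E enol triflate.

17 ⇒ 15 + 16. The C9–C11 bond is cut, leaving the C9 ketone. The forward step is a 1,2-addition to a hindered enone carbonyl.

15 ⇒ 14 ⇒ 13. The C2–O and C3–O bonds are cut, leaving the C2=C3 alkene. The dihydroxylation is placed where the only other alkene is the electron-poor enone. It must occur on the face opposite the axial methyls at C10 and C4.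

13 ⇒ 12 ⇒ 11. The C2=C3 alkene is traced to the C3 ketone through its enol triflate. The forward step needs enolisation of the C3 ketone (possible only towards C2) in preference to γ-deprotonation of the enone.

11 ⇒ 9 (through 10), the key disconnection. The C3–C4 bond is cut. Ring A opens, the C4 quaternary carbon reverts to an isopropenyl group and C3 to a nitrile carbon. The bicycle collapses to a monocyclic, doubly alkylated derivative of 1 in which C5 is purchased and C10 is set by alkylation. The forward step needs a tertiary C4 radical made selectively at the isopropenyl group and a 6-exo closure onto the nitrile that outruns reduction of the radical. In one sentence: ring A is annulated onto the ring of 1, which becomes ring B, by a hydrogen-atom-transfer radical cyclisation of the isopropenyl group onto a pendant nitrile.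

9 ⇒ 6 ⇒ 4 (through 8, 7 and 5). The C3–N bond and the C3 oxidation level are traced to the terminal carbon of an allyl group. The three carbons are brought in by alkylation rather than by conjugate addition to an unsaturated nitrile, because the adduct anion of such an addition could add a second time, intramolecularly, to C7 of the enone. The forward steps need anti-Markovnikov functionalisation of the monosubstituted alkene only.

4 ⇒ 2 + 3. The C1–C10 bond is cut. The second alkylation of the C10 enolate must occur anti to the neighbouring isopropenyl group, which places the methyl cis and the three-carbon arm trans to the future C4, as a trans ring fusion requires.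

2 ⇒ 1. The C10–C20 bond is cut, leaving the commercial terpene.

## Other disconnections considered

Alternative 1: the biomimetic cut of C4–C5 and C9–C10 (first to come to mind). The forward key step is a Lewis-acid or Cp2TiCl (trivalent titanium) opening of (R)-14,15-epoxygeranylgeranyl acetate A1 with bicyclisation to the 3-hydroxy-8(17),13-diene acetate A2. The chosen plan is preferred for three reasons. The epoxide of A1 must be made enantioselectively at one of four similar trisubstituted alkenes. The terminating elimination is expected to give the exocyclic C8=C17 alkene or mixtures rather than C7=C8, and moving it later with acid conflicts with the allylic acetate. The cyclisation also delivers an equatorial C3 hydroxyl that must be erased to reach the C2=C3 alkene, so ring A still needs the same four operations as here. In the chosen plan the C7=C8 alkene, C17 and the absolute configuration are bought with 1.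

Alternative 2: an enzymatic cut of the same two bonds. A class 2 diterpene cyclase (an ent-copalyl diphosphate synthase) would convert geranylgeranyl diphosphate A3 into ent-copalyl diphosphate A4, setting both rings and C5, C9 and C10 in the ent series in one step. It is not preferred because A4 has an unoxidised ring A and the exocyclic alkene. C2 and C3 are then unactivated methylenes that no small reagent oxidises selectively, so a second enzymatic hydroxylation of unknown site selectivity would be needed. The enzyme solves the part of the problem that is also solvable chemically and leaves the 2,3-diol untouched.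

Alternative 3: a cut of C2–C3 by ring-closing metathesis. 2,6-Dimethylcyclohex-2-en-1-one A5 would undergo conjugate addition of a prenyl nucleophile through its γ-carbon and enolate allylation to give diene A6. A ruthenium alkylidene (second-generation Grubbs catalyst) would then close ring A to the bicyclic ketone A7 with the C2=C3 alkene in place. The metathesis itself should be reliable. The plan is not preferred because the absolute configuration would rest on an enantioselective γ-selective prenyl conjugate addition to an α-substituted enone, for which no general method exists, and because ring B arrives saturated, so the C7=C8 alkene must be introduced afterwards. Compound 1 supplies both features at no cost.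

Key step: step 5

Remark: "up" and "down" refer to the usual labdane drawing (ring A left, C10 at the upper ring junction); in every bicyclic compound below the C10 methyl is down and H-5 is up (ent series), and ring atoms carry labdane numbers.
Remark: 2 is carried on as its C6 epimer mixture, because both epimers give the same enolate in step 2.

## Route

Step 1
Reactants: 1 (S)-(+)-carvone
Product: 2 (5S)-6-methylcarvone (6R epimer major)
Conditions: LiN(i-Pr)2, THF, −78 °C; MeI, −78 → 0 °C
Reagents that add atoms: iodomethane, CI
Why: Kinetic α′-deprotonation of the enone gives the cross-conjugated enolate, which is methylated at C6 (enolate alkylation); the new centre forms as an epimer mixture that is planarised again in step 2.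

Step 2
Reactants: 2 (5S)-6-methylcarvone; 3 allyl bromide
Product: 4 (5R,6R)-6-allyl-6-methylcarvone (allyl trans to isopropenyl)
Conditions: LiN(i-Pr)2, THF, −78 → 0 °C; then 3, −78 °C → rt
Reagents that add atoms: none
Why: Enolate alkylation; the tetrasubstituted enolate should be allylated on the face anti to the adjacent isopropenyl group, which sets quaternary C10 with the methyl cis and the three-carbon arm trans to the future C4, the arrangement a trans-fused ring A requires.

Step 3
Reactants: 4 (5R,6R)-6-allyl-6-methylcarvone
Product: 6 6-(3-hydroxypropyl)-6-methylcarvone, via catechol boronate 5 (not isolated)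
Conditions: RhCl(PPh3)3 (2 mol%), catecholborane, THF, 0 °C → rt; then NaBO3·4H2O, THF/H2O, rt
Reagents that add atoms: sodium perborate (water of crystallisation omitted), O[B-]1(O)OO[B-](O)(O)OO1.[Na+].[Na+]
Why: Rhodium-catalysed hydroboration is selective for the monosubstituted alkene over the 1,1-disubstituted isopropenyl group, the enone alkene and the ketone, and places boron on the terminal carbon; perborate oxidation is mild enough to spare the enone.

Step 4
Reactants: 6 6-(3-hydroxypropyl)-6-methylcarvone
Product: 9 6-(2-cyanoethyl)-6-methylcarvone, via aldehyde 7 (not isolated), via aldimine 8 (not isolated)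
Conditions: TEMPO (10 mol%), PhI(OAc)2, NH4OAc, MeCN/H2O 9:1, rt
Reagents that add atoms: ammonium acetate, CC(=O)[O-].[NH4+]
Why: One-pot oxoammonium oxidation to the aldehyde, condensation with ammonia and a second oxidation converts a primary alcohol into the nitrile of the same carbon count; the alkenes and the hindered enone should not react.

Step 5
Reactants: 9 6-(2-cyanoethyl)-6-methylcarvone
Product: 11 ent-11-nordrim-7-ene-3,9-dione, via ketimine 10 (not isolated)
Conditions: Fe(acac)3 (0.5 equiv), PhSiH3, degassed EtOH, 60 °C; then 1 M HCl, THF, rt
Reagents that add atoms: water, O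
Why: Metal-hydride hydrogen-atom-transfer (Mukaiyama-type) radical cyclisation of an alkenyl nitrile: the iron hydride formed from Fe(acac)3 and PhSiH3 transfers a hydrogen atom to the CH2 terminus of the electron-rich 1,1-disubstituted isopropenyl group, not to the electron-poor trisubstituted enone alkene, and so gives the tertiary C4 radical. This nucleophilic radical adds to the nitrile carbon in a 6-exo-dig closure that forms the C3–C4 bond and ring A; the iminyl radical is reduced and protonated to ketimine 10, which aqueous acid hydrolyses to the C3 ketone. The closest known reaction type is the iron-hydride-initiated cyclisation of alkenyl nitriles to cyclic ketones, and the titanocene chloride epoxide–nitrile radical cyclisation makes the same kind of bond. No new stereocentre arises, since C4 becomes the gem-dimethyl carbon. The trans ring fusion is inherited: the two reacting arms sit trans-diequatorial on the half-chair of ring B, as fixed by the carvone centre (C5) and by step 2 (C10), and only that arrangement can close. The step needs site-selective hydrogen-atom transfer and cyclisation ahead of reduction of the radical; the first is secured by alkene electronics, the second by the quaternary C10 (gem-disubstituent effect), the pre-organised arms and the low stationary concentration of the hydride.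

Step 6
Reactants: 11 ent-11-nordrim-7-ene-3,9-dione
Product: 12 3-(trifluoromethylsulfonyloxy)-ent-11-nordrima-2,7-dien-9-one
Conditions: KN(SiMe3)2 (1.05 equiv), THF, −78 °C; PhNTf2, −78 → 0 °C
Reagents that add atoms: N-phenylbis(trifluoromethanesulfonimide), O=S(=O)(N(c1ccccc1)S(=O)(=O)C(F)(F)F)C(F)(F)F
Why: Kinetic enolisation and O-sulfonylation (enol triflate formation); the C3 ketone can enolise only towards C2 because C4 is quaternary, while the enone has no α′ hydrogen and its γ-deprotonation at C6 should be slower at −78 °C.

Step 7
Reactants: 12 3-(trifluoromethylsulfonyloxy)-ent-11-nordrima-2,7-dien-9-one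
Product: 13 ent-11-nordrima-2,7-dien-9-one
Conditions: Pd(OAc)2 (5 mol%), PPh3, Bu3N, HCO2H, DMF, 60 °C
Reagents that add atoms: none
Why: Palladium-catalysed formate reduction of a vinyl triflate (oxidative addition, formate decarboxylation, C–H reductive elimination) leaves the C2=C3 alkene; the enone is inert under these conditions.

Step 8
Reactants: 13 ent-11-nordrima-2,7-dien-9-one
Product: 14 2,3-dihydroxy-ent-11-nordrim-7-en-9-one (both hydroxyls up)
Conditions: OsO4 (5 mol%), N-methylmorpholine N-oxide, acetone/H2O, rt → 40 °C
Reagents that add atoms: osmium tetroxide (oxygen carrier), O=[Os](=O)(=O)=O; N-methylmorpholine N-oxide, C[N+]1([O-])CCOCC1; water, O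
Why: Catalytic syn-dihydroxylation (Upjohn conditions) should attack the electron-richer C2=C3 alkene rather than the conjugated C7=C8 alkene, from the face opposite the axial methyls at C10 and C4; this sets C2 (oxygen equatorial) and C3 (oxygen axial) as the cis-diol of the target.

Step 9
Reactants: 14 2,3-dihydroxy-ent-11-nordrim-7-en-9-one
Product: 15 2,3-O-isopropylidene-2,3-dihydroxy-ent-11-nordrim-7-en-9-one
Conditions: 2,2-dimethoxypropane, pyridinium p-toluenesulfonate (5 mol%), acetone, rt
Reagents that add atoms: 2,2-dimethoxypropane, COC(C)(C)OC
Why: Acid-catalysed transketalisation of a cis-1,2-diol to the acetonide, which protects both hydroxyls through the organometallic, oxidative and Mitsunobu steps.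

Step 10
Reactants: 15 2,3-O-isopropylidene-2,3-dihydroxy-ent-11-nordrim-7-en-9-one; 16 vinylmagnesium bromide
Product: 17 9-vinyl-9-hydroxy-2,3-O-isopropylidene-2,3-dihydroxy-ent-11-nordrim-7-ene (vinyl up; OH down)
Conditions: CeCl3 (anhydrous), CH2=CHMgBr, THF, −78 → 0 °C; aq. NH4Cl
Reagents that add atoms: none
Why: Organocerium 1,2-addition to a hindered, non-enolisable enone carbonyl; attack opposite the C10 methyl should give mainly the carbinol with the oxygen down, and the C9 configuration is erased in step 13 in any case.

Step 11
Reactants: 18 ethyl acetoacetate
Product: 19 ethyl (E)-3-(trifluoromethylsulfonyloxy)but-2-enoate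
Conditions: Tf2O, aq. Me4NOH, hexanes, 0–5 °C
Reagents that add atoms: trifluoromethanesulfonic anhydride, O=S(=O)(OS(=O)(=O)C(F)(F)F)C(F)(F)F
Why: O-sulfonylation of a β-keto ester enolate under non-chelating conditions (tetramethylammonium counter-ion) should give the E enol triflate, with the triflate trans to the ester.

Step 12
Reactants: 17 9-vinyl carbinol; 19 ethyl (E)-3-(trifluoromethylsulfonyloxy)but-2-enoate
Product: 21 ethyl 9-hydroxy-2,3-O-isopropylidene-2,3-dihydroxy-ent-labda-7,13E-dien-15-oate (9-OH down), via B-alkyl-9-BBN 20 (not isolated)
Conditions: 9-BBN (2.5 equiv), THF, 0 °C → rt; then 19, Pd(dppf)Cl2 (5 mol%), aq. K3PO4, DMF, rt → 45 °C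
Reagents that add atoms: none
Why: 9-BBN adds only to the monosubstituted vinyl group with boron on C12, and the B-alkyl Suzuki–Miyaura coupling forms C12–C13 with retention of the enol triflate geometry, giving the E-trisubstituted enoate.

Step 13
Reactants: 21 ethyl 9-hydroxy-2,3-O-isopropylidene-2,3-dihydroxy-ent-labda-7,13E-dien-15-oate
Product: 22 ethyl 2,3-O-isopropylidene-2,3-dihydroxy-7-oxo-ent-labda-8,13E-dien-15-oate
Conditions: pyridinium chlorochromate [C5H5NH][CrO3Cl] (3 equiv), 4 Å molecular sieves, CH2Cl2, rt
Reagents that add atoms: none
Why: Oxidative 1,3-transposition of a tertiary allylic alcohol (Babler–Dauben oxidation): the chromate ester shifts from C9 to C7 by a [3,3] process and is oxidised to the enone, which also relieves the congestion at C9.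

Step 14
Reactants: 22 ethyl 2,3-O-isopropylidene-2,3-dihydroxy-7-oxo-ent-labda-8,13E-dien-15-oate
Product: 23 ethyl 7-hydroxy-2,3-O-isopropylidene-2,3-dihydroxy-ent-labda-8,13E-dien-15-oate (7-OH down)
Conditions: NaBH4, CeCl3·7H2O, MeOH, −40 → 0 °C
Reagents that add atoms: none
Why: Luche 1,2-reduction; axial hydride delivery on the face opposite the C10 methyl should place the C7 hydroxyl down (cis to that methyl), as in the reduction of steroidal 4-en-3-ones, and the enoate ester is not reduced.

Step 15
Reactants: 23 ethyl 7-hydroxy-2,3-O-isopropylidene-2,3-dihydroxy-ent-labda-8,13E-dien-15-oate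
Product: 26 ethyl 2,3-O-isopropylidene-2,3-dihydroxy-ent-labda-7,13E-dien-15-oate, via N-allyl sulfonylhydrazine 24 (not isolated), via allylic diazene 25 (not isolated)
Conditions: PPh3, diethyl azodicarboxylate, 2-nitrobenzenesulfonylhydrazide, N-methylmorpholine, −30 °C → rt
Reagents that add atoms: none
Why: Mitsunobu displacement with inversion puts nitrogen on the upper face of C7; loss of the sulfinic acid gives the monoalkyl diazene, whose retro-ene loss of N2 delivers hydrogen to the upper face of C9 and moves the alkene to C7=C8 (reductive allylic transposition). This sets C9 with C11 down, cis to the C10 methyl.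

Step 16
Reactants: 26 ethyl 2,3-O-isopropylidene-2,3-dihydroxy-ent-labda-7,13E-dien-15-oate
Product: 27 2,3-O-isopropylidene-ent-labda-7,13E-diene-2,3,15-triol
Conditions: i-Bu2AlH (2.5 equiv), CH2Cl2, −78 °C; aq. potassium sodium tartrate
Reagents that add atoms: none
Why: Hydride reduction of the conjugated ester to the allylic alcohol by two 1,2-additions, without change of alkene geometry; the acetonide is stable.

Step 17
Reactants: 27 2,3-O-isopropylidene-ent-labda-7,13E-diene-2,3,15-triol
Product: 28 ent-labda-7,13E-diene-2,3,15-triol (2-OH and 3-OH up)
Conditions: AcOH/H2O/THF 3:1:1, 45 °C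
Reagents that add atoms: none
Why: Acid-catalysed acetonide hydrolysis under conditions mild enough to leave the primary allylic alcohol and the C7=C8 alkene in place.

Step 18
Reactants: 28 ent-labda-7,13E-diene-2,3,15-triol
Product: 29 CNP0254679.1 (2-acetoxy-3-hydroxy-ent-labda-7,13E-dien-15-yl acetate)
Conditions: Ac2O (2.2 equiv), pyridine, CH2Cl2, 0 °C → rt, no acyl-transfer catalyst
Reagents that add atoms: acetic anhydride, CC(=O)OC(C)=O
Why: Selective O-acylation; the primary C15 hydroxyl and the equatorial C2 hydroxyl should react, while the axial C3 hydroxyl, flanked by the C4 gem-dimethyl group, should not in the absence of an acyl-transfer catalyst.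

## Compound list

1 | (S)-(+)-carvone, (5S)-2-methyl-5-(prop-1-en-2-yl)cyclohex-2-en-1-one | O=C1C(C)=CC[C@H](C(C)=C)C1 | starting material
2 | (5S,6R)-2,6-dimethyl-5-(prop-1-en-2-yl)cyclohex-2-en-1-one (major; used with its 6S epimer) | O=C1C(C)=CC[C@H](C(C)=C)[C@H]1C | intermediate
3 | allyl bromide | C=CCBr | starting material
4 | (5R,6R)-6-allyl-2,6-dimethyl-5-(prop-1-en-2-yl)cyclohex-2-en-1-one (allyl trans, methyl cis to isopropenyl) | O=C1C(C)=CC[C@H](C(C)=C)[C@@]1(C)CC=C | intermediate
5 | catechol boronate of 4 (boron on the terminal carbon of the former allyl group) | O=C1C(C)=CC[C@H](C(C)=C)[C@@]1(C)CCCB3Oc4ccccc4O3 | intermediate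
6 | 6-(3-hydroxypropyl) analogue of 4 | O=C1C(C)=CC[C@H](C(C)=C)[C@@]1(C)CCCO | intermediate
7 | 6-(3-oxopropyl) analogue (aldehyde) | O=C1C(C)=CC[C@H](C(C)=C)[C@@]1(C)CCC=O | intermediate
8 | aldimine of 7 | O=C1C(C)=CC[C@H](C(C)=C)[C@@]1(C)CCC=N | intermediate
9 | 6-(2-cyanoethyl) analogue (cyanoethyl trans to isopropenyl) | O=C1C(C)=CC[C@H](C(C)=C)[C@@]1(C)CCC#N | intermediate
10 | C3 ketimine of 11 | O=C1C(C)=CC[C@@H]2C(C)(C)C(=N)CC[C@@]12C | intermediate
11 | ent-11-nordrim-7-ene-3,9-dione, (4aR,8aR)-2,5,5,8a-tetramethyl-4a,5,8,8a-tetrahydronaphthalene-1,6(4H,7H)-dione (trans-fused; C10 methyl down, H-5 up) | O=C1C(C)=CC[C@@H]2C(C)(C)C(=O)CC[C@@]12C | intermediate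
12 | C3 enol triflate of 11 (C2=C3) | O=C1C(C)=CC[C@@H]2C(C)(C)C(OS(=O)(=O)C(F)(F)F)=CC[C@@]12C | intermediate
13 | ent-11-nordrima-2,7-dien-9-one | O=C1C(C)=CC[C@@H]2C(C)(C)C=CC[C@@]12C | intermediate
14 | 2,3-dihydroxy-ent-11-nordrim-7-en-9-one (cis-diol, both OH up; 2-OH equatorial, 3-OH axial) | O=C1C(C)=CC[C@@H]2C(C)(C)[C@@H](O)[C@@H](O)C[C@@]12C | intermediate
15 | 2,3-acetonide of 14 | O=C1C(C)=CC[C@@H]2C(C)(C)[C@H]3OC(C)(C)O[C@H]3C[C@@]12C | intermediate
16 | vinylmagnesium bromide | C=C[Mg]Br | starting material
17 | C9 tertiary carbinol from 15 (vinyl up, OH down; 2,3-acetonide) | C=C[C@@]1(O)C(C)=CC[C@@H]2C(C)(C)[C@H]3OC(C)(C)O[C@H]3C[C@@]12C | intermediate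
18 | ethyl acetoacetate | CCOC(=O)CC(C)=O | starting material
19 | ethyl (E)-3-(trifluoromethylsulfonyloxy)but-2-enoate | CCOC(=O)/C=C(\C)OS(=O)(=O)C(F)(F)F | intermediate
20 | B-alkyl-9-BBN from 17 (boron on C12) | B4(C5CCCC4CCC5)CC[C@@]1(O)C(C)=CC[C@@H]2C(C)(C)[C@H]3OC(C)(C)O[C@H]3C[C@@]12C | intermediate
21 | ethyl 9-hydroxy-ent-labda-7,13E-dien-15-oate 2,3-acetonide (9-OH down) | CCOC(=O)/C=C(\C)CC[C@@]1(O)C(C)=CC[C@@H]2C(C)(C)[C@H]3OC(C)(C)O[C@H]3C[C@@]12C | intermediate
22 | ethyl 7-oxo-ent-labda-8,13E-dien-15-oate 2,3-acetonide | CCOC(=O)/C=C(\C)CCC1=C(C)C(=O)C[C@@H]2C(C)(C)[C@H]3OC(C)(C)O[C@H]3C[C@@]12C | intermediate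
23 | ethyl 7-hydroxy-ent-labda-8,13E-dien-15-oate 2,3-acetonide (7-OH down, cis to the C10 methyl) | CCOC(=O)/C=C(\C)CCC1=C(C)[C@H](O)C[C@@H]2C(C)(C)[C@H]3OC(C)(C)O[C@H]3C[C@@]12C | intermediate
24 | C7 N-allyl-N-(2-nitrobenzenesulfonyl)hydrazine (nitrogen up) | CCOC(=O)/C=C(\C)CCC1=C(C)[C@@H](N(N)S(=O)(=O)c4ccccc4[N+](=O)[O-])C[C@@H]2C(C)(C)[C@H]3OC(C)(C)O[C@H]3C[C@@]12C | intermediate
25 | C7 allylic diazene (nitrogen up) | CCOC(=O)/C=C(\C)CCC1=C(C)[C@@H](N=N)C[C@@H]2C(C)(C)[C@H]3OC(C)(C)O[C@H]3C[C@@]12C | intermediate
26 | ethyl ent-labda-7,13E-dien-15-oate 2,3-acetonide (H-9 up, C11 down) | CCOC(=O)/C=C(\C)CC[C@@H]1C(C)=CC[C@@H]2C(C)(C)[C@H]3OC(C)(C)O[C@H]3C[C@@]12C | intermediate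
27 | ent-labda-7,13E-diene-2,3,15-triol 2,3-acetonide | OC/C=C(\C)CC[C@@H]1C(C)=CC[C@@H]2C(C)(C)[C@H]3OC(C)(C)O[C@H]3C[C@@]12C | intermediate
28 | (2S,3R,5S,9R,10S)-ent-labda-7,13E-diene-2,3,15-triol | OC/C=C(\C)CC[C@@H]1C(C)=CC[C@@H]2C(C)(C)[C@@H](O)[C@@H](O)C[C@@]12C | intermediate
29 | CNP0254679.1, (2S,3R,5S,9R,10S)-2-acetoxy-3-hydroxy-ent-labda-7,13E-dien-15-yl acetate | CC(=O)OC/C=C(\C)CC[C@@H]1C(C)=CC[C@@H]2C(C)(C)[C@@H](O)[C@@H](OC(C)=O)C[C@@]12C | target

## Step count and least certain steps

Total: 18 steps. Longest linear sequence: 17 steps (steps 1–10 and 12–18); step 11 prepares the coupling partner.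

Step 5 (key step). The 6-exo-dig addition of the tertiary radical to the nitrile is slow, so a second hydrogen-atom transfer may reduce the radical first (net hydrogenation of the isopropenyl group), or the alkene may isomerise to the isopropylidene. Fallback, setting out from 6: Dess–Martin oxidation would give aldehyde 7 as an isolated compound. Under the same Fe(acac)3/PhSiH3 conditions the tertiary radical would add to the aldehyde carbonyl (6-exo-trig, far faster than addition to a nitrile) to give the C3-epimeric 3-hydroxy-ent-11-nordrim-7-en-9-one F1. A second Dess–Martin oxidation returns to the route at 11.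

Step 6. Deprotonation may occur at the γ-position (C6) of the enone instead of at C2, leading to sulfonylation of the dienolate. Fallback, setting out from 11: condensation with tosylhydrazide should occur only at the unconjugated C3 carbonyl (the C9 carbonyl is conjugated and flanked by quaternary C10 and the C8 methyl) to give the C3 tosylhydrazone F2. Bamford–Stevens decomposition (NaOMe, diglyme, 150 °C) gives the carbene, which can shift hydrogen only from C2, and the route is rejoined at 13.

Step 13. Chromate ester formation at the very hindered tertiary carbinol may be slow, so acid-promoted ionisation with dehydration to a triene or loss of the acetonide may compete with the [3,3] shift. Fallback, setting out from 21: a redox-neutral 1,3-transposition catalysed by Ph3SiOReO3 would move the hydroxyl suprafacially from C9 to C7, driven by formation of the tetrasubstituted alkene, and return directly to 23 without a new compound. If C7 were formed as an epimer mixture, MnO2 oxidation would converge on 22.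

Step 15. Mitsunobu displacement at the pseudo-equatorial C7 carbinol next to the tetrasubstituted alkene may be slow, so elimination to the ring diene or SN2′ attack may erode yield and stereochemical fidelity. Fallback, setting out from 23: formylation (formic acetic anhydride, pyridine) gives the C7 allylic formate F3. Zerovalent palladium generated from Pd(OAc)2 and PBu3 ionises it with inversion, and the hydride from the formate is delivered from the metal to the more substituted terminus C9, on the face opposite the leaving group. This returns to the route at 26.

Step 18. Acetylation may run on to the axial O3, or stop short at O2, and the acetyl group may migrate between O2 and O3. Fallback, setting out from 28: Bu2SnO in refluxing toluene gives the 2,3-O-dibutylstannylene acetal F4, in which the equatorial O2 is the activated oxygen. AcCl (2 equiv) at 0 °C then acylates O2 and the free primary hydroxyl and returns to the route at 29.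

## Further compounds

F1 | step 5 | 3-hydroxy-ent-11-nordrim-7-en-9-one (C3 epimer mixture) | O=C1C(C)=CC[C@@H]2C(C)(C)C(O)CC[C@@]12C
F2 | step 6 | C3 tosylhydrazone of 11 | O=C1C(C)=CC[C@@H]2C(C)(C)C(=NNS(=O)(=O)c3ccc(C)cc3)CC[C@@]12C
F0 | step 13 | none | none
F3 | step 15 | C7 formate of 23 (formate down) | CCOC(=O)/C=C(\C)CCC1=C(C)[C@H](OC=O)C[C@@H]2C(C)(C)[C@H]3OC(C)(C)O[C@H]3C[C@@]12C
F4 | step 18 | 2,3-O-dibutylstannylene acetal of 28 | OC/C=C(\C)CC[C@@H]1C(C)=CC[C@@H]2C(C)(C)[C@H]3O[Sn](CCCC)(CCCC)O[C@H]3C[C@@]12C
A1 | alternative 1 | (R)-14,15-epoxygeranylgeranyl acetate | CC(=O)OC/C=C(\C)CC/C=C(\C)CC/C=C(\C)CC[C@H]1OC1(C)C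
A2 | alternative 1 | 3-hydroxy-ent-labda-8(17),13E-dien-15-yl acetate (3-OH equatorial) | CC(=O)OC/C=C(\C)CC[C@@H]1C(=C)CC[C@@H]2C(C)(C)[C@H](O)CC[C@@]12C
A3 | alternative 2 | (E,E,E)-geranylgeranyl diphosphate | CC(C)=CCC/C(C)=C/CC/C(C)=C/CC/C(C)=C/COP(=O)(O)OP(=O)(O)O
A4 | alternative 2 | ent-copalyl diphosphate | OP(=O)(O)OP(=O)(O)OC/C=C(\C)CC[C@@H]1C(=C)CC[C@@H]2C(C)(C)CCC[C@@]12C
A5 | alternative 3 | 2,6-dimethylcyclohex-2-en-1-one | CC1CCC=C(C)C1=O
A6 | alternative 3 | 2-allyl-2,6-dimethyl-3-(2-methylbut-3-en-2-yl)cyclohexan-1-one (allyl trans to the C3 substituent) | O=C1C(C)CC[C@H](C(C)(C)C=C)[C@@]1(C)CC=C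
A7 | alternative 3 | ent-11-nordrim-2-en-9-one | O=C1C(C)CC[C@@H]2C(C)(C)C=CC[C@@]12C
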